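The numbers in the tables were generated by integration for substances that don't exist; scatter was added.

In millimolar, beta holds 2.60 mM of D against 0.86 mM of J. I suspected that J takes D one for one, so I reckoned with the excess, [D] charged minus [J] charged, 1.74 mM for beta.

| flask | E | D | J | remark | time |
|---|---|---|---|---|---|
| ash | 0.050 M | 1.6 mol% | 0.86 mM | run made earlier |  |
| oak | 0.050 M | 3 mol% | 0.86 mM | run made earlier |  |
| birch | 0.050 M | 3.8 mol% | 0.86 mM | run made earlier |  |
| beta | 0.050 M | 5.2 mol% | 0.86 mM |  | 10 d |
| theta | 0.050 M | 1.5 mol% | 0.86 mM |  | 10 d |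

- ash (time / d: Q / %, E / %): 0.625: 0, 99.6; 1.67: 0, 99.5; 3.00: 0.1, 98.4; 5.00: 0.1, 97.3
- oak (time / d: Q / %, E / %): 0.625: 0.2, 98.0; 1.67: 4.8, 94.5; 3.00: 13.8, 86.1; 5.00: 29.0, 69.6
- birch (time / d: Q / %, E / %): 0.625: 1.6, 98.8; 1.67: 8.0, 92.1; 3.00: 20.9, 79.6; 5.00: 42.1, 56.7

(each reading ± 0.5 percentage points)

- the average divides the monomer in chains by the number of chains begun, living and dead together
- the earlier runs do not show the number of chains; that part of a forecast is a guess

- which of the two ends with the longer chains by the average number of monomer units in a chain (chains begun, living or dead) ("neither" if they lie within 10%) (beta / theta / neither)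
- average number of monomer units in a chain (chains begun, living or dead) at the end, beta
- average number of monomer units in a chain (chains begun, living or dead) at the end, theta

The excess is −0.0600 mM for ash, which had 0.1% of Q by 5.00 d, against 29.0% for oak. Oak and birch then gave me the order of the rate:

oak: excess 0.640 mM, ln([E] charged/[E]) = 0.362, per mM 0.566 mM⁻¹

birch: excess 1.04 mM, ln([E] charged/[E]) = 0.567, per mM 0.546 mM⁻¹

These readings stand close, so I took the rate as first order in the excess. Scaling birch to beta's excess and time gave:

ln([E] charged/[E]) = 1.90, [E] left 15.0%, E reacted 42.5 mM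

If the whole excess began chains, beta's length was 24.4.

The weak link was that count, since theta's excess is −0.110 mM. So I reforged it per chain. Birch's last stretch reads as a slope of 0.170 d⁻¹, and counting its whole excess as living ends gives an estimate:

growth per chain = 8.15 d⁻¹, length over 10 d = 81.5

That length applies to theta if its few chains begin early and its E stays near the charge, and it puts theta ahead of beta.

The forecast differed, naming beta, with 27 (17 to 36) for beta and 1.5 (1 to 6) for theta: “Theta lies below the threshold, so its chains are only stubs of about one or two units.”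

The flask gave theta, with 48.5 for beta and 175 for theta.

    E + G → Q + G, rate k1*[G]*[E] (k = 0.00412 M⁻¹ s⁻¹)
    E + D → G + Q (k = 3.75 × 10⁻⁵ M⁻¹ s⁻¹)
    E → X (k = 3.41 × 10⁻⁸ s⁻¹)
    D + J → L (k = 1.67 M⁻¹ s⁻¹)

Theta's excess lay on J's side: 0.110 mM, or 12.8% of J's charge, and the flask kept 13.1% of J, while D, the limiting reagent of that pair, stood at 0% and [G] at 2.29 × 10⁻⁶ M. In theta, E had a half-life of 240 d towards X against 850 d towards Q, and at 10.0 d X stood at 2.89% and Q at 0.800%. A neighbour of theta charged with 6 mol% of D has an excess of 2.14 mM; its [G] of 0.00107 M and its remaining D of 1.07 mM together make 2.14 mM, and its chains averaged 43.6 units.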